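**Plan**

- Carbocycle numbering: C1 (quaternary), C2 (C–OH), C3 (acyl), C4 (C=O), C5 (pyran C–C), C6 (pyran C–O6). C1 is stereogenic only because C2 and C6 differ, and the isopropenyl group of the C1 side chain can reach O2 or O6 through a six-membered ring that contains C1 and the chain stereocentre.
- Cuts, in retrosynthetic order: methyl ester; 2H-pyran ring (O6–CMe2 and C5–CH, back to 3-methylbut-2-enal); C3–acyl bond; a temporary O6–C(tertiary) ether on the isopropenyl carbon is put back and then cut to a C1-prochiral 2,2-dialkylcyclohexane-1,3,5-trione.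
- The trione is cut at C2–C3 and C5–C6 (dialkylmalonate plus acetoacetate dianion), then at C1–chain and C1–prenyl (malonate alkylations), and the chain at the C–C bond next to its stereocentre.
- Forward: chain iodide, quaternary malonate, carbocycle, temporary dihydropyran ring (sets C1), C3 acylation, zinc reopening, 2H-pyran ring, free acid.
- Stereochemistry: the chain centre comes from an Evans alkylation, C1 from that centre by substrate control in the cycloetherification, the acyl centre from (R)-2-methylbutanoic acid, and the E-enoate is bought in with bromide 4.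

Key step: step 9

Remark: methyl (E)-4-bromo-2-methylbut-2-enoate (4) is taken as a purchasable reagent (it is the allylic bromination product of methyl tiglate).
Remark: compounds with the cyclic tricarbonyl unit are enolized and are drawn as one tautomer each; the CIP label of C1 changes with the tautomer drawn, while its spatial arrangement is fixed from step 9 on.

**Step 1**
Reactants: 1 (S)-4-benzyl-1,3-oxazolidin-2-one; 2 3-methylbut-2-enoyl chloride
Product: 3 (S)-4-benzyl-3-(3-methylbut-2-enoyl)-1,3-oxazolidin-2-one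
Conditions: n-BuLi, THF, −78 °C; then 2, −78 to 0 °C
Reagents that add atoms: none
Why: N-acylation of the lithiated oxazolidinone with an acid chloride is the standard entry to Evans imides and leaves the benzyl-bearing stereocentre untouched.

**Step 2**
Reactants: 3 (S)-4-benzyl-3-(3-methylbut-2-enoyl)-1,3-oxazolidin-2-one; 4 methyl (E)-4-bromo-2-methylbut-2-enoate
Product: 5 methyl (2E,5S)-5-{[(4S)-4-benzyl-2-oxo-1,3-oxazolidin-3-yl]carbonyl}-2,6-dimethylhepta-2,6-dienoate
Conditions: NaN(SiMe3)2, THF, −78 °C; then 4, −78 to −40 °C; cold NH4Cl quench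
Reagents that add atoms: none
Why: Evans alkylation in its deconjugative form (as used for lavandulol-type units), in which the chelated sodium Z-dienolate reacts at its α-carbon with the allylic bromide by SN2 on the face away from the benzyl group, which sets the chain stereocentre and leaves the E-enoate of the electrophile unchanged.

**Step 3**
Reactants: 5 methyl (2E,5S)-5-{[(4S)-4-benzyl-2-oxo-1,3-oxazolidin-3-yl]carbonyl}-2,6-dimethylhepta-2,6-dienoate
Product: 7 methyl (2E,5S)-5-(hydroxymethyl)-2,6-dimethylhepta-2,6-dienoate, via aldehyde 6 (not isolated)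
Conditions: NaBH4, THF/H2O, 0 °C to rt
Reagents that add atoms: none
Why: Reductive removal of the auxiliary, in which NaBH4 in wet THF reduces the activated exocyclic imide carbonyl through the aldehyde to the primary alcohol faster than it touches a conjugated methyl ester, the fast second reduction keeping the α-centre of the transient β,γ-unsaturated aldehyde intact.

**Step 4**
Reactants: 7 methyl (2E,5S)-5-(hydroxymethyl)-2,6-dimethylhepta-2,6-dienoate
Product: 8 methyl (2E,5S)-5-(iodomethyl)-2,6-dimethylhepta-2,6-dienoate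
Conditions: I2, PPh3, imidazole, CH2Cl2, 0 °C to rt
Reagents that add atoms: iodine, II
Why: Appel-type iodination converts the primary alcohol into the iodide under neutral conditions by SN2 at the CH2 group, so the adjacent stereocentre and the olefins are not touched.

**Step 5**
Reactants: 9 dimethyl malonate; 10 prenyl bromide (1-bromo-3-methylbut-2-ene)
Product: 11 dimethyl 2-(3-methylbut-2-en-1-yl)malonate
Conditions: NaH, THF, 0 °C; then 10, 0 °C to rt (9 in excess)
Reagents that add atoms: none
Why: Malonic ester alkylation with a reactive allylic bromide, with an excess of the malonate to hold back dialkylation.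

**Step 6**
Reactants: 11 dimethyl 2-(3-methylbut-2-en-1-yl)malonate; 8 methyl (2E,5S)-5-(iodomethyl)-2,6-dimethylhepta-2,6-dienoate
Product: 12 dimethyl 2-(3-methylbut-2-en-1-yl)-2-[(2R,4E)-5-(methoxycarbonyl)-2-(prop-1-en-2-yl)hex-4-en-1-yl]malonate
Conditions: NaH, DMF, 0 °C; then 8, 60 °C
Reagents that add atoms: none
Why: Second malonic ester alkylation, an SN2 displacement of the primary iodide that creates the quaternary carbon (future C1, not yet stereogenic), with the prenyl group put on first so that no enolizable malonate ever carries the enoate arm and a 5-exo intramolecular Michael addition is excluded.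

**Step 7**
Reactants: 12 dimethyl 2-(3-methylbut-2-en-1-yl)-2-[(2R,4E)-5-(methoxycarbonyl)-2-(prop-1-en-2-yl)hex-4-en-1-yl]malonate; 13 allyl acetoacetate
Product: 15 allyl 3-[(2R,4E)-5-(methoxycarbonyl)-2-(prop-1-en-2-yl)hex-4-en-1-yl]-3-(3-methylbut-2-en-1-yl)-2,4,6-trioxocyclohexane-1-carboxylate (enolized; both epimers at ring C3), via open-chain diketo ester 14 (not isolated)
Conditions: 13, NaH then n-BuLi, THF, 0 °C (dianion in excess); then 12, 0 °C to rt; then 1 M HCl
Reagents that add atoms: none
Why: Claisen acylation of the acetoacetate dianion at its γ-carbon by one malonate ester followed by Dieckmann closure of the doubly activated α-carbon on the second ester builds the carbocycle (bonds C5–C6 and C2–C3), driven by the stable enolate of the cyclic tricarbonyl product, while the conjugated α-branched chain ester is the least electrophilic of the three esters.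

**Step 8**
Reactants: 15 allyl 3-[(2R,4E)-5-(methoxycarbonyl)-2-(prop-1-en-2-yl)hex-4-en-1-yl]-3-(3-methylbut-2-en-1-yl)-2,4,6-trioxocyclohexane-1-carboxylate
Product: 17 methyl (2E,5R)-2-methyl-6-[1-(3-methylbut-2-en-1-yl)-2,4,6-trioxocyclohexyl]-5-(prop-1-en-2-yl)hex-2-enoate, via β-keto acid 16 (not isolated)
Conditions: Pd(OAc)2 (cat.), PPh3, HCO2H, Et3N, THF, rt
Reagents that add atoms: none
Why: Tsuji–Trost deallylation, in which zerovalent palladium ionizes the allyl ester, formate reduces the allyl fragment to propene and the β-keto acid loses CO2 at room temperature, which spares the methyl enoate and restores the local mirror symmetry about C1.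

**Step 9**
Reactants: 17 methyl (2E,5R)-2-methyl-6-[1-(3-methylbut-2-en-1-yl)-2,4,6-trioxocyclohexyl]-5-(prop-1-en-2-yl)hex-2-enoate
Product: 19 methyl (2E)-4-[(2R,3R,4aS)-2-(iodomethyl)-2-methyl-4a-(3-methylbut-2-en-1-yl)-5,7-dioxo-3,4,4a,5,6,7-hexahydro-2H-chromen-3-yl]-2-methylbut-2-enoate (one epimer at the iodomethyl carbon drawn), via alkylmercury trifluoroacetate 18 (not isolated)
Conditions: Hg(OCOCF3)2, MeCN, −20 to 0 °C; then KI, I2, 0 °C; aq. Na2S2O3 work-up
Reagents that add atoms: iodine, II; potassium iodide, [K+].[I-] (the two exchange in triiodide)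
Why: Divalent mercury binds the 1,1-disubstituted isopropenyl olefin rather than the trisubstituted prenyl or the electron-poor enoate olefin (the order known from limonene), an enol oxygen next to C1 adds anti to the metal at the tertiary carbon, and triiodide then cleaves the primary C–Hg bond of 18 to leave the iodomethyl group. The closest known reaction type is the intramolecular oxymercuration or iodoetherification of alkenyl 1,3-diones and phenols, run here as a choice between two diastereotopic enol oxygens. The one new ring, the dihydropyran O6–C6–C1–CH2–CH–C(tertiary), closes 6-exo-trig with Markovnikov regiochemistry. C1 is set by the chain stereocentre: the forming chair is fused to the flat dienone, so the other ring carbon on C1 is equatorial and the prenyl group axial, and only closure through the oxygen that becomes O6 lets the enoate arm sit equatorial and trans to that prenyl group, whereas closure through O2 would place the arm 1,3-diaxial to it. The ether carbon bearing CH3 and CH2I is the second new centre, expected with the metal-bearing methylene equatorial, but it is destroyed again in step 11, so either epimer serves. The step needs olefin selectivity, secured by the preference of mercury for the least hindered olefin and a primary C–Hg bond, and oxygen selectivity, secured by the chair preference above and helped by the reversibility of oxymercuration with the trifluoroacetate, which lets the adducts drain to the more stable diastereomer.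

**Step 10**
Reactants: 19 methyl (2E)-4-[(2R,3R,4aS)-2-(iodomethyl)-2-methyl-4a-(3-methylbut-2-en-1-yl)-5,7-dioxo-3,4,4a,5,6,7-hexahydro-2H-chromen-3-yl]-2-methylbut-2-enoate; 20 (R)-2-methylbutanoic acid
Product: 22 methyl (2E)-4-[(2R,3R,4aR)-5-hydroxy-2-(iodomethyl)-2-methyl-6-[(2R)-2-methylbutanoyl]-4a-(3-methylbut-2-en-1-yl)-7-oxo-3,4,4a,7-tetrahydro-2H-chromen-3-yl]-2-methylbut-2-enoate, via enol ester 21 (not isolated)
Conditions: 20, DCC, DMAP, CH2Cl2, 0 °C to rt
Reagents that add atoms: none
Why: Steglich O-acylation of the C2/C4 enol followed by the DMAP-mediated 1,3 O-to-C acyl shift (the usual route to 2-acyl-1,3-diones) places the acyl group on C3, the only carbon between two free carbonyls now that O6 is held in the ether, and carries the acid stereocentre in unchanged.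

**Step 11**
Reactants: 22 methyl (2E)-4-[(2R,3R,4aR)-5-hydroxy-2-(iodomethyl)-2-methyl-6-[(2R)-2-methylbutanoyl]-4a-(3-methylbut-2-en-1-yl)-7-oxo-3,4,4a,7-tetrahydro-2H-chromen-3-yl]-2-methylbut-2-enoate
Product: 23 methyl (2E,5R)-6-[(1S)-2,6-dihydroxy-3-[(2R)-2-methylbutanoyl]-1-(3-methylbut-2-en-1-yl)-4-oxocyclohexa-2,5-dien-1-yl]-2-methyl-5-(prop-1-en-2-yl)hex-2-enoate
Conditions: Zn dust, AcOH, EtOH, rt
Reagents that add atoms: none
Why: Zinc inserts into the C–I bond and the β-alkoxy organozinc undergoes Boord-type reductive elimination with the vinylogous carboxylate O6 as leaving group, which regenerates the isopropenyl group without positional isomers and frees O6–H while C1, now fixed by the C3 acyl group, stays as set.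

**Step 12**
Reactants: 23 methyl (2E,5R)-6-[(1S)-2,6-dihydroxy-3-[(2R)-2-methylbutanoyl]-1-(3-methylbut-2-en-1-yl)-4-oxocyclohexa-2,5-dien-1-yl]-2-methyl-5-(prop-1-en-2-yl)hex-2-enoate; 24 3-methylbut-2-enal
Product: 26 methyl (2E,5R)-6-[(8R)-7-hydroxy-2,2-dimethyl-6-[(2R)-2-methylbutanoyl]-8-(3-methylbut-2-en-1-yl)-5-oxo-5,8-dihydro-2H-chromen-8-yl]-2-methyl-5-(prop-1-en-2-yl)hex-2-enoate, via oxatriene 25 (not isolated)
Conditions: 24, ethylenediammonium diacetate (cat.), toluene, 70 °C
Reagents that add atoms: none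
Why: Knoevenagel condensation of the enal at C5, the only unsubstituted nucleophilic ring carbon, gives a 1-oxatriene that closes by oxa-6π electrocyclization on O6, the carbonyl oxygen outside the acyl chelate, which keeps both the acyl–enol hydrogen bond and the cross-conjugated C4 ketone and creates no stereocentre.

**Step 13**
Reactants: 26 methyl (2E,5R)-6-[(8R)-7-hydroxy-2,2-dimethyl-6-[(2R)-2-methylbutanoyl]-8-(3-methylbut-2-en-1-yl)-5-oxo-5,8-dihydro-2H-chromen-8-yl]-2-methyl-5-(prop-1-en-2-yl)hex-2-enoate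
Product: 27 (2E,5R)-6-[(8R)-7-hydroxy-2,2-dimethyl-6-[(2R)-2-methylbutanoyl]-8-(3-methylbut-2-en-1-yl)-5-oxo-5,8-dihydro-2H-chromen-8-yl]-2-methyl-5-(prop-1-en-2-yl)hex-2-enoic acid
Conditions: LiOH, THF/MeOH/H2O, 40 °C; then 1 M HCl
Reagents that add atoms: lithium hydroxide, [Li+].[OH-]
Why: Saponification of the methyl ester, during which the tricarbonyl unit is present as its enolate and is thereby protected from retro-Claisen cleavage and from epimerization at the acyl α-carbon.

**Compound list**

1 | (S)-4-benzyl-1,3-oxazolidin-2-one | O=C1N[C@@H](Cc2ccccc2)CO1 | starting material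
2 | 3-methylbut-2-enoyl chloride | CC(C)=CC(Cl)=O | starting material
3 | (S)-4-benzyl-3-(3-methylbut-2-enoyl)-1,3-oxazolidin-2-one | CC(C)=CC(=O)N1[C@@H](Cc2ccccc2)COC1=O | intermediate
4 | methyl (E)-4-bromo-2-methylbut-2-enoate | BrC/C=C(\C)C(=O)OC | starting material
5 | methyl (2E,5S)-5-{[(4S)-4-benzyl-2-oxo-1,3-oxazolidin-3-yl]carbonyl}-2,6-dimethylhepta-2,6-dienoate | C=C(C)[C@H](C/C=C(\C)C(=O)OC)C(=O)N1[C@@H](Cc2ccccc2)COC1=O | intermediate
6 | methyl (2E,5S)-5-formyl-2,6-dimethylhepta-2,6-dienoate (aldehyde; not isolated) | C=C(C)[C@H](C/C=C(\C)C(=O)OC)C=O | intermediate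
7 | methyl (2E,5S)-5-(hydroxymethyl)-2,6-dimethylhepta-2,6-dienoate | C=C(C)[C@H](C/C=C(\C)C(=O)OC)CO | intermediate
8 | methyl (2E,5S)-5-(iodomethyl)-2,6-dimethylhepta-2,6-dienoate | C=C(C)[C@H](C/C=C(\C)C(=O)OC)CI | intermediate
9 | dimethyl malonate | COC(=O)CC(=O)OC | starting material
10 | prenyl bromide (1-bromo-3-methylbut-2-ene) | CC(C)=CCBr | starting material
11 | dimethyl 2-(3-methylbut-2-en-1-yl)malonate | COC(=O)C(CC=C(C)C)C(=O)OC | intermediate
12 | dimethyl 2-(3-methylbut-2-en-1-yl)-2-[(2R,4E)-5-(methoxycarbonyl)-2-(prop-1-en-2-yl)hex-4-en-1-yl]malonate | C=C(C)[C@H](C/C=C(\C)C(=O)OC)CC(CC=C(C)C)(C(=O)OC)C(=O)OC | intermediate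
13 | allyl acetoacetate (prop-2-en-1-yl 3-oxobutanoate) | CC(=O)CC(=O)OCC=C | starting material
14 | prop-2-en-1-yl 6-(methoxycarbonyl)-6-[(2R,4E)-5-(methoxycarbonyl)-2-(prop-1-en-2-yl)hex-4-en-1-yl]-9-methyl-3,5-dioxodec-8-enoate (open-chain diketo ester; both epimers at C6; not isolated) | C=C(C)[C@H](C/C=C(\C)C(=O)OC)CC(CC=C(C)C)(C(=O)OC)C(=O)CC(=O)CC(=O)OCC=C | intermediate
15 | allyl 3-[(2R,4E)-5-(methoxycarbonyl)-2-(prop-1-en-2-yl)hex-4-en-1-yl]-3-(3-methylbut-2-en-1-yl)-2,4,6-trioxocyclohexane-1-carboxylate (drawn as an enol; both epimers at ring C3) | C=C(C)[C@H](C/C=C(\C)C(=O)OC)CC1(CC=C(C)C)C(=O)CC(=O)C(C(=O)OCC=C)=C1O | intermediate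
16 | 3-[(2R,4E)-5-(methoxycarbonyl)-2-(prop-1-en-2-yl)hex-4-en-1-yl]-3-(3-methylbut-2-en-1-yl)-2,4,6-trioxocyclohexane-1-carboxylic acid (β-keto acid; drawn as an enol; not isolated) | C=C(C)[C@H](C/C=C(\C)C(=O)OC)CC1(CC=C(C)C)C(=O)CC(=O)C(C(=O)O)=C1O | intermediate
17 | methyl (2E,5R)-2-methyl-6-[1-(3-methylbut-2-en-1-yl)-2,4,6-trioxocyclohexyl]-5-(prop-1-en-2-yl)hex-2-enoate (C1 not stereogenic; exists as the 2,6-dihydroxy-4-oxo dienol) | C=C(C)[C@H](C/C=C(\C)C(=O)OC)CC1(CC=C(C)C)C(=O)CC(=O)CC1=O | intermediate
18 | {[(2R,3R,4aS)-3-[(2E)-4-methoxy-3-methyl-4-oxobut-2-en-1-yl]-2-methyl-4a-(3-methylbut-2-en-1-yl)-5,7-dioxo-3,4,4a,5,6,7-hexahydro-2H-chromen-2-yl]methyl}mercury trifluoroacetate (not isolated) | FC(F)(F)C(=O)O[Hg]C[C@@]3(C)[C@H](C/C=C(\C)C(=O)OC)C[C@]1(CC=C(C)C)C(=O)CC(=O)C=C1O3 | intermediate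
19 | methyl (2E)-4-[(2R,3R,4aS)-2-(iodomethyl)-2-methyl-4a-(3-methylbut-2-en-1-yl)-5,7-dioxo-3,4,4a,5,6,7-hexahydro-2H-chromen-3-yl]-2-methylbut-2-enoate (one epimer at the iodomethyl carbon drawn) | IC[C@@]3(C)[C@H](C/C=C(\C)C(=O)OC)C[C@]1(CC=C(C)C)C(=O)CC(=O)C=C1O3 | intermediate
20 | (R)-2-methylbutanoic acid | CC[C@@H](C)C(=O)O | starting material
21 | (2R,3R,4aS)-2-(iodomethyl)-3-[(2E)-4-methoxy-3-methyl-4-oxobut-2-en-1-yl]-2-methyl-4a-(3-methylbut-2-en-1-yl)-7-oxo-3,4,4a,7-tetrahydro-2H-chromen-5-yl (2R)-2-methylbutanoate (enol ester; not isolated) | IC[C@@]3(C)[C@H](C/C=C(\C)C(=O)OC)C[C@]1(CC=C(C)C)C(OC(=O)[C@H](C)CC)=CC(=O)C=C1O3 | intermediate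
22 | methyl (2E)-4-[(2R,3R,4aR)-5-hydroxy-2-(iodomethyl)-2-methyl-6-[(2R)-2-methylbutanoyl]-4a-(3-methylbut-2-en-1-yl)-7-oxo-3,4,4a,7-tetrahydro-2H-chromen-3-yl]-2-methylbut-2-enoate | IC[C@@]3(C)[C@H](C/C=C(\C)C(=O)OC)C[C@]1(CC=C(C)C)C(O)=C(C(=O)[C@H](C)CC)C(=O)C=C1O3 | intermediate
23 | methyl (2E,5R)-6-[(1S)-2,6-dihydroxy-3-[(2R)-2-methylbutanoyl]-1-(3-methylbut-2-en-1-yl)-4-oxocyclohexa-2,5-dien-1-yl]-2-methyl-5-(prop-1-en-2-yl)hex-2-enoate | C=C(C)[C@H](C/C=C(\C)C(=O)OC)C[C@]1(CC=C(C)C)C(O)=C(C(=O)[C@H](C)CC)C(=O)C=C1O | intermediate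
24 | 3-methylbut-2-enal | CC(C)=CC=O | starting material
25 | methyl (2E,5R)-6-[(1R)-2-hydroxy-3-[(2R)-2-methylbutanoyl]-5-(3-methylbut-2-en-1-ylidene)-1-(3-methylbut-2-en-1-yl)-4,6-dioxocyclohex-2-en-1-yl]-2-methyl-5-(prop-1-en-2-yl)hex-2-enoate (oxatriene; not isolated) | C=C(C)[C@H](C/C=C(\C)C(=O)OC)C[C@]1(CC=C(C)C)C(O)=C(C(=O)[C@H](C)CC)C(=O)C(=CC=C(C)C)C1=O | intermediate
26 | methyl (2E,5R)-6-[(8R)-7-hydroxy-2,2-dimethyl-6-[(2R)-2-methylbutanoyl]-8-(3-methylbut-2-en-1-yl)-5-oxo-5,8-dihydro-2H-chromen-8-yl]-2-methyl-5-(prop-1-en-2-yl)hex-2-enoate | C=C(C)[C@H](C/C=C(\C)C(=O)OC)C[C@]1(CC=C(C)C)C(O)=C(C(=O)[C@H](C)CC)C(=O)C2=C1OC(C)(C)C=C2 | intermediate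
27 | (2E,5R)-6-[(8R)-7-hydroxy-2,2-dimethyl-6-[(2R)-2-methylbutanoyl]-8-(3-methylbut-2-en-1-yl)-5-oxo-5,8-dihydro-2H-chromen-8-yl]-2-methyl-5-(prop-1-en-2-yl)hex-2-enoic acid | C=C(C)[C@H](C/C=C(\C)C(=O)O)C[C@]1(CC=C(C)C)C(O)=C(C(=O)[C@H](C)CC)C(=O)C2=C1OC(C)(C)C=C2 | target

**Count and risks**

Total steps: 13. Longest linear sequence: 12 (steps 1–4 and 6–13, from compound 1); step 5 is a one-step branch.

Steps most likely to fail:

1. Step 9. The two enol oxygens may not be told apart well enough (closure through O2 by way of a twist-boat), and mercury may also attack the prenyl olefin or the enol carbons C3/C5. The fallback sets out from 17 and gives up the temporary ring. Direct Steglich acylation of 17 with acid 20 (DCC, DMAP, CH2Cl2) should lead through the enol ester F3 to a mixture of 23 and its C1 epimer F4. These are diastereomers because of the chain and acyl centres and would be separated by chromatography. The route is rejoined at compound 23, and steps 9–11 fall away.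

2. Step 7. Acylation of the dianion by the neopentyl-type malonate ester may be slow, which leaves time for proton transfer from, or attack at, the chain enoate and for incomplete ring closure. The fallback sets out from 12. One equivalent of KOH in MeOH should hydrolyse one of the two mutually activated malonate esters to the half-ester F1. 1,1'-Carbonyldiimidazole would turn it into the acyl imidazolide F2, which should acylate the dianion of 13 at −78 °C, where the enoate is inert, to give 14. Compound 14 is then closed with DBU in THF to 15, where the route is rejoined.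

3. Step 12. Condensation of the chelated acyl trione with an enolizable enal may be slow against self-condensation of 24, and the oxatriene may close on the C4 oxygen instead of O6. The fallback sets out from 23. C5 prenylation with prenyl bromide 10 (NaOMe, MeOH, 0 °C, the alkylation known from the hop β-acids) should give the C5-prenyl trione F5. Dehydrogenation with DDQ in toluene at room temperature then generates the oxatriene without base or heat, and its closure returns the route to compound 26. The oxatriene is the same as in step 12, so this removes the condensation problem but not a thermodynamic preference for the wrong oxygen.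

**Further compounds**

F1 | step 7 | 2-(methoxycarbonyl)-2-[(2R,4E)-5-(methoxycarbonyl)-2-(prop-1-en-2-yl)hex-4-en-1-yl]-5-methylhex-4-enoic acid (half-ester; both epimers at C2) | C=C(C)[C@H](C/C=C(\C)C(=O)OC)CC(CC=C(C)C)(C(=O)OC)C(=O)O
F2 | step 7 | acyl imidazolide of F1 (1H-imidazol-1-yl ketone in place of CO2H) | C=C(C)[C@H](C/C=C(\C)C(=O)OC)CC(CC=C(C)C)(C(=O)OC)C(=O)n1ccnc1
F3 | step 9 | enol (2R)-2-methylbutanoate of 17 at one of the oxygens flanking C1 (both C1 epimers) | C=C(C)[C@H](C/C=C(\C)C(=O)OC)CC1(CC=C(C)C)C(OC(=O)[C@H](C)CC)=CC(=O)CC1=O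
F4 | step 9 | C1 epimer of 23, methyl (2E,5R)-6-[(1R)-2,6-dihydroxy-3-[(2R)-2-methylbutanoyl]-1-(3-methylbut-2-en-1-yl)-4-oxocyclohexa-2,5-dien-1-yl]-2-methyl-5-(prop-1-en-2-yl)hex-2-enoate | C=C(C)[C@H](C/C=C(\C)C(=O)OC)C[C@@]1(CC=C(C)C)C(O)=C(C(=O)[C@H](C)CC)C(=O)C=C1O
F5 | step 12 | C5-(3-methylbut-2-en-1-yl) derivative of 23 | C=C(C)[C@H](C/C=C(\C)C(=O)OC)C[C@]1(CC=C(C)C)C(O)=C(C(=O)[C@H](C)CC)C(=O)C(CC=C(C)C)=C1O
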